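**Plan**

1. Chain numbering C1–C15 is used throughout (C1=C2 vinyl, C3 carbinol, C14 Br, C15 Cl); the core is a 7-oxabicyclo[2.2.1]heptane with ring bond C6–C11 and oxygen bridge C7–O–C10.
2. Cuts, in order: C15–Cl and C14–Br (back to the C14=C15 olefin); C9–C10, with a C8 carbonyl as helper (back to a 2-diazoacetyl oxolane); C10–O and C11–C12 (back to a γ-lactone); C6–C11 (back to a 6,7-epoxide); C8–O (back to (S)-linalool, which maps onto C1–C8).
3. Forward: (S)-linalool supplies C3; allylic oxidation and Sharpless epoxidation set C6 and C7; propanoate dianion opens the epoxide at C6 with inversion and lactonises; enolate alkylation anti to the C6 chain sets quaternary C11; lactone reduction and etherification give the oxolane (ring 1).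
4. C8 is oxidised to the acid and extended by diazomethane (C9). The key event is insertion of the rhodium carbene at C9 into the C10–H bond. It is possible because that bond is α to the oxolane oxygen and sits cis-1,3 to the acyl group on C7, five atoms from the carbene carbon. It closes the oxolanone ring and the six-membered carbocycle together and fixes C10.
5. The C8 carbonyl is then removed; Shi epoxidation sets C14, bromide opens the epoxide with inversion, chloride enters at C15 through the bromonium ion, and desilylation ends the route.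

Key step: step 12

Assumption: (S)-(+)-linalool of high enantiomeric purity is taken as a purchasable chiral-pool material.

**Route**

Step 1
Reactants: 1 (S)-linalool
Product: 2 (S)-linalyl triethylsilyl ether
Conditions: Et3SiOTf, 2,6-lutidine, CH2Cl2, −78 → 0 °C
Reagents that add atoms: triethylsilyl trifluoromethanesulfonate, CC[Si](CC)(CC)OS(=O)(=O)C(F)(F)F
Why: Silylation of the tertiary alcohol with a silyl triflate leaves C3 untouched and keeps this hydroxyl from attacking the later 6,7-epoxide.

Step 2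
Reactants: 2 (S)-linalyl triethylsilyl ether
Product: 3 (E)-allylic alcohol
Conditions: SeO2 (cat.), t-BuOOH, salicylic acid (cat.), CH2Cl2, 0 °C → rt
Reagents that add atoms: selenium dioxide, O=[Se]=O (catalytic oxygen carrier); tert-butyl hydroperoxide, CC(C)(C)OO (terminal oxidant)
Why: Riley allylic oxidation (ene reaction, then [2,3]-sigmatropic shift) should oxidise the (E)-methyl group of the gem-dimethyl olefin selectively; the vinyl group has no allylic hydrogen.

Step 3
Reactants: 3 (E)-allylic alcohol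
Product: 4 epoxy alcohol
Conditions: Ti(OiPr)4 (10 mol%), L-(+)-diethyl tartrate (12 mol%), t-BuOOH, 4 Å molecular sieves, CH2Cl2, −20 °C
Reagents that add atoms: tert-butyl hydroperoxide, CC(C)(C)OO
Why: Sharpless asymmetric epoxidation of the primary allylic alcohol; L-(+)-tartrate should deliver oxygen to the face that gives the (2S,3S)-epoxide, which sets C6 and C7 by reagent control.

Step 4
Reactants: 4 epoxy alcohol
Product: 5 bis-silyl epoxide
Conditions: Et3SiCl, imidazole, CH2Cl2, 0 °C
Reagents that add atoms: chlorotriethylsilane, CC[Si](CC)(CC)Cl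
Why: Silylation of the primary alcohol blocks Payne rearrangement in the basic step that follows and installs a group that step 9 oxidises directly.

Step 5
Reactants: 5 bis-silyl epoxide; 6 propanoic acid
Product: 8 methyl lactone (C11 epimers), via γ-hydroxy acid 7 (not isolated)
Conditions: 6, LiN(iPr)2 (2 equiv per 6), THF–DMPU, 0 °C; then 5, 50 °C; AcOH; PhH, 50 °C
Reagents that add atoms: none
Why: Epoxide opening by a carboxylic acid dianion (SN2 at the less substituted carbon C6, with inversion) followed by lactonisation of the γ-hydroxy acid; C6 is set by the inversion, C7 keeps its oxygen, and the C11 epimers converge in step 6.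

Step 6
Reactants: 8 methyl lactone (C11 epimers); 9 5-bromo-2-methylpent-2-ene
Product: 10 quaternary lactone
Conditions: LiN(iPr)2, THF, −78 °C; then 9, DMPU, −78 → −20 °C
Reagents that add atoms: none
Why: Lactone enolate alkylation; the electrophile should approach anti to the C6 side chain (and to the C7 CH2OSiEt3 group), which places the new chain trans to the C6 chain and sets quaternary C11 by substrate control.

Step 7
Reactants: 10 quaternary lactone
Product: 11 diol
Conditions: LiAlH4, THF, 0 °C → rt
Reagents that add atoms: none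
Why: Hydride reduction of the lactone to the 1,4-diol; silyl ethers and olefins are not touched and no stereocenter is involved.

Step 8
Reactants: 11 diol
Product: 13 oxolane, via primary tosylate 12 (not isolated)
Conditions: TsCl, pyridine, DMAP (cat.), 0 → 60 °C
Reagents that add atoms: none
Why: Selective sulfonylation of the primary hydroxyl and intramolecular Williamson etherification (5-exo-tet) by the tertiary hydroxyl; the C7–O bond is not broken, so C7 is retained.

Step 9
Reactants: 13 oxolane
Product: 14 aldehyde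
Conditions: (COCl)2, DMSO, CH2Cl2, −78 → −30 °C; then Et3N
Reagents that add atoms: none
Why: Under Swern conditions a primary triethylsilyl ether is cleaved by the chlorosulfonium salt and oxidised in the same operation, while the tertiary silyl ether should stay.

Step 10
Reactants: 14 aldehyde
Product: 15 carboxylic acid
Conditions: NaClO2, NaH2PO4, 2-methylbut-2-ene (large excess), t-BuOH/H2O, 0 °C → rt
Reagents that add atoms: sodium chlorite, [Na+].[O-]Cl=O
Why: Pinnick oxidation of the non-enolisable aldehyde; the scavenger olefin protects the substrate olefins from hypochlorous acid.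

Step 11
Reactants: 15 carboxylic acid
Product: 17 diazoketone, via acid chloride 16 (not isolated)
Conditions: 1-chloro-N,N,2-trimethylprop-1-en-1-amine, CH2Cl2, 0 °C; then CH2N2 (excess), Et2O, 0 °C
Reagents that add atoms: diazomethane, C=[N+]=[N-]
Why: Neutral acid chloride formation with an α-chloroenamine spares the silyl ether, and acylation of diazomethane (first stage of the Arndt–Eistert sequence) brings in C9.

Step 12
Reactants: 17 diazoketone
Product: 18 oxabicyclic ketone
Conditions: Rh2(OAc)4 (1 mol%), CH2Cl2, 25 °C, slow addition of 17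
Reagents that add atoms: none
Why: Dirhodium tetraacetate (divalent rhodium) should expel N2 from 17 to give an electrophilic rhodium carbene at C9, which inserts in a concerted three-centre transition state into the C10–H bond cis to the acyl group, the developing positive charge at C10 being stabilised by a lone pair of the ring oxygen. The closest known reaction type is the rhodium-catalysed 1,5 C–H insertion of α-alkoxy α'-diazoketones next to ether oxygen, which gives 3(2H)-furanones, bridged bicyclic ethers included. One bond closes two rings: the oxolan-3-one ring O–C7–C8–C9–C10 (1,5-insertion, five-membered) and with it the carbocycle C6–C7–C8–C9–C10–C11 (six-membered), that is, the 7-oxabicyclo[2.2.1]heptane. The new stereocenter C10 is controlled by C7, because only the C10 hydrogen on the face of the diazoacetyl group can be reached, so the bridge must form cis. The step needs site selectivity for C10–H over the C5 methylene of the neighbouring side chain (also a 1,5 relation) and over the two olefins: the ether oxygen activates C10–H and inductively deactivates C–H bonds further away, the olefins could only be reached through rings of eight or more atoms, and slow addition suppresses carbene dimerisation.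

Step 13
Reactants: 18 oxabicyclic ketone
Product: 20 deoxygenated oxabicycle, via tosylhydrazone 19 (not isolated)
Conditions: TsNHNH2, EtOH, 60 °C; then catecholborane, CHCl3, 0 °C; NaOAc·3H2O, reflux
Reagents that add atoms: none
Why: Tosylhydrazone reduction with catecholborane (hydroboration of C=N, then acetate-induced loss of sulfinate and of N2 from the diazene) removes the helper carbonyl under nearly neutral conditions, which avoids the β-alkoxide elimination expected under Wolff–Kishner conditions.

Step 14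
Reactants: 20 deoxygenated oxabicycle
Product: 21 epoxide
Conditions: D-fructose-derived Shi ketone (30 mol%), Oxone (2KHSO5·KHSO4·K2SO4), K2CO3, Bu4NHSO4, MeCN/dimethoxymethane/aqueous buffer (pH 10.5), 0 °C
Reagents that add atoms: potassium peroxymonosulfate, [K+].[O-]S(=O)(=O)OO
Why: Shi epoxidation through a chiral dioxirane; the trisubstituted olefin should react far faster than the vinyl group, and the spiro transition state of the D-fructose-derived ketone should give the (R)-epoxide at C14 by reagent control.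

Step 15
Reactants: 21 epoxide
Product: 22 bromohydrin
Conditions: Li2NiBr4, THF, 0 °C → rt
Reagents that add atoms: dilithium tetrabromonickelate, [Li+].[Li+].[Ni+2].[Br-].[Br-].[Br-].[Br-]
Why: SN2 epoxide opening by soft bromide at the less substituted carbon C14 with inversion should give the (14S)-bromide and the tertiary alcohol.

Step 16
Reactants: 22 bromohydrin
Product: 24 bromochloride silyl ether, via chlorosulfite 23 (not isolated)
Conditions: SOCl2, pyridine, CH2Cl2, −20 → 0 °C
Reagents that add atoms: thionyl chloride, O=S(Cl)Cl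
Why: Chlorination of a tertiary alcohol with neighbouring-group participation: the chlorosulfite ionises with bromine bridging, chloride opens the bromonium ion at the tertiary carbon C15, and C14 keeps its configuration because bromine never leaves it.

Step 17
Reactants: 24 bromochloride silyl ether
Product: 25 target compound CNP0297543.1
Conditions: HF·pyridine, pyridine, THF, 0 °C → rt
Reagents that add atoms: none
Why: Fluoride-mediated desilylation of the tertiary silyl ether under buffered conditions that should leave the secondary bromide, the tertiary chloride and the allylic carbinol intact.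

**Compound list**

1 | (S)-(+)-linalool, (3S)-3,7-dimethylocta-1,6-dien-3-ol | C=C[C@@](C)(O)CCC=C(C)C | starting material
2 | (3S)-3,7-dimethyl-3-(triethylsilyloxy)octa-1,6-diene | C=C[C@@](C)(O[Si](CC)(CC)CC)CCC=C(C)C | intermediate
3 | (2E,6S)-2,6-dimethyl-6-(triethylsilyloxy)octa-2,7-dien-1-ol | C=C[C@@](C)(O[Si](CC)(CC)CC)CC/C=C(\C)CO | intermediate
4 | [(2S,3S)-2-methyl-3-[(3S)-3-methyl-3-(triethylsilyloxy)pent-4-en-1-yl]oxiran-2-yl]methanol | C=C[C@@](C)(O[Si](CC)(CC)CC)CC[C@@H]1O[C@@]1(C)CO | intermediate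
5 | triethylsilyl ether of 4 at the primary hydroxyl | C=C[C@@](C)(O[Si](CC)(CC)CC)CC[C@@H]1O[C@@]1(C)CO[Si](CC)(CC)CC | intermediate
6 | propanoic acid | CCC(=O)O | starting material
7 | (3S,4R)-4-hydroxy-2,4-dimethyl-3-[(3S)-3-methyl-3-(triethylsilyloxy)pent-4-en-1-yl]-5-(triethylsilyloxy)pentanoic acid, C2 epimers, present as dilithium salt | C=C[C@@](C)(O[Si](CC)(CC)CC)CC[C@@H](C(C)C(=O)O)[C@@](C)(O)CO[Si](CC)(CC)CC | intermediate
8 | (4S,5R)-3,5-dimethyl-4-[(3S)-3-methyl-3-(triethylsilyloxy)pent-4-en-1-yl]-5-[(triethylsilyloxy)methyl]oxolan-2-one, C3 epimers | C=C[C@@](C)(O[Si](CC)(CC)CC)CC[C@H]1C(C)C(=O)O[C@@]1(C)CO[Si](CC)(CC)CC | intermediate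
9 | 5-bromo-2-methylpent-2-ene | CC(C)=CCCBr | starting material
10 | (3S,4S,5R)-3,5-dimethyl-3-(4-methylpent-3-en-1-yl)-4-[(3S)-3-methyl-3-(triethylsilyloxy)pent-4-en-1-yl]-5-[(triethylsilyloxy)methyl]oxolan-2-one | C=C[C@@](C)(O[Si](CC)(CC)CC)CC[C@H]1[C@](C)(CCC=C(C)C)C(=O)O[C@@]1(C)CO[Si](CC)(CC)CC | intermediate
11 | (2S,3S,4R)-2,4-dimethyl-2-(4-methylpent-3-en-1-yl)-3-[(3S)-3-methyl-3-(triethylsilyloxy)pent-4-en-1-yl]-5-(triethylsilyloxy)pentane-1,4-diol | C=C[C@@](C)(O[Si](CC)(CC)CC)CC[C@@H]([C@](C)(CCC=C(C)C)CO)[C@@](C)(O)CO[Si](CC)(CC)CC | intermediate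
12 | 1-O-(4-methylbenzenesulfonyl) derivative of 11 | C=C[C@@](C)(O[Si](CC)(CC)CC)CC[C@@H]([C@](C)(CCC=C(C)C)COS(=O)(=O)c1ccc(C)cc1)[C@@](C)(O)CO[Si](CC)(CC)CC | intermediate
13 | (2R,3S,4S)-2,4-dimethyl-4-(4-methylpent-3-en-1-yl)-3-[(3S)-3-methyl-3-(triethylsilyloxy)pent-4-en-1-yl]-2-[(triethylsilyloxy)methyl]oxolane | C=C[C@@](C)(O[Si](CC)(CC)CC)CC[C@H]1[C@](C)(CCC=C(C)C)CO[C@@]1(C)CO[Si](CC)(CC)CC | intermediate
14 | (2R,3S,4S)-2,4-dimethyl-4-(4-methylpent-3-en-1-yl)-3-[(3S)-3-methyl-3-(triethylsilyloxy)pent-4-en-1-yl]oxolane-2-carbaldehyde | C=C[C@@](C)(O[Si](CC)(CC)CC)CC[C@H]1[C@](C)(CCC=C(C)C)CO[C@@]1(C)C=O | intermediate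
15 | (2R,3S,4S)-2,4-dimethyl-4-(4-methylpent-3-en-1-yl)-3-[(3S)-3-methyl-3-(triethylsilyloxy)pent-4-en-1-yl]oxolane-2-carboxylic acid | C=C[C@@](C)(O[Si](CC)(CC)CC)CC[C@H]1[C@](C)(CCC=C(C)C)CO[C@@]1(C)C(=O)O | intermediate
16 | acid chloride of 15 | C=C[C@@](C)(O[Si](CC)(CC)CC)CC[C@H]1[C@](C)(CCC=C(C)C)CO[C@@]1(C)C(=O)Cl | intermediate
17 | 2-diazo-1-[(2R,3S,4S)-2,4-dimethyl-4-(4-methylpent-3-en-1-yl)-3-[(3S)-3-methyl-3-(triethylsilyloxy)pent-4-en-1-yl]oxolan-2-yl]ethan-1-one | C=C[C@@](C)(O[Si](CC)(CC)CC)CC[C@H]1[C@](C)(CCC=C(C)C)CO[C@@]1(C)C(=O)C=[N+]=[N-] | intermediate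
18 | (1R,4R,5S,6S)-1,5-dimethyl-5-(4-methylpent-3-en-1-yl)-6-[(3S)-3-methyl-3-(triethylsilyloxy)pent-4-en-1-yl]-7-oxabicyclo[2.2.1]heptan-2-one | C=C[C@@](C)(O[Si](CC)(CC)CC)CC[C@H]1[C@](C)(CCC=C(C)C)[C@H]2CC(=O)[C@]1(C)O2 | intermediate
19 | 4-methylbenzenesulfonylhydrazone of 18 | C=C[C@@](C)(O[Si](CC)(CC)CC)CC[C@H]1[C@](C)(CCC=C(C)C)[C@H]2CC(=NNS(=O)(=O)c3ccc(C)cc3)[C@]1(C)O2 | intermediate
20 | triethylsilyl ether of (3S)-5-[(1S,2S,3S,4R)-1,3-dimethyl-3-(4-methylpent-3-en-1-yl)-7-oxabicyclo[2.2.1]heptan-2-yl]-3-methylpent-1-en-3-ol | C=C[C@@](C)(O[Si](CC)(CC)CC)CC[C@H]1[C@](C)(CCC=C(C)C)[C@H]2CC[C@]1(C)O2 | intermediate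
21 | triethylsilyl ether of (3S)-5-[(1S,2S,3S,4R)-3-[2-[(2R)-3,3-dimethyloxiran-2-yl]ethyl]-1,3-dimethyl-7-oxabicyclo[2.2.1]heptan-2-yl]-3-methylpent-1-en-3-ol | C=C[C@@](C)(O[Si](CC)(CC)CC)CC[C@H]1[C@](C)(CC[C@H]3OC3(C)C)[C@H]2CC[C@]1(C)O2 | intermediate
22 | (3S)-3-bromo-5-[(1R,2S,3S,4S)-2,4-dimethyl-3-[(3S)-3-methyl-3-(triethylsilyloxy)pent-4-en-1-yl]-7-oxabicyclo[2.2.1]heptan-2-yl]-2-methylpentan-2-ol | C=C[C@@](C)(O[Si](CC)(CC)CC)CC[C@H]1[C@](C)(CC[C@H](Br)C(C)(C)O)[C@H]2CC[C@]1(C)O2 | intermediate
23 | chlorosulfite ester of 22 at the tertiary hydroxyl | C=C[C@@](C)(O[Si](CC)(CC)CC)CC[C@H]1[C@](C)(CC[C@H](Br)C(C)(C)OS(=O)Cl)[C@H]2CC[C@]1(C)O2 | intermediate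
24 | triethylsilyl ether of the target | C=C[C@@](C)(O[Si](CC)(CC)CC)CC[C@H]1[C@](C)(CC[C@H](Br)C(C)(C)Cl)[C@H]2CC[C@]1(C)O2 | intermediate
25 | (3S)-5-[(1S,2S,3S,4R)-3-[(3S)-3-bromo-4-chloro-4-methylpentyl]-1,3-dimethyl-7-oxabicyclo[2.2.1]heptan-2-yl]-3-methylpent-1-en-3-ol (CNP0297543.1) | C=C[C@@](C)(O)CC[C@H]1[C@](C)(CC[C@H](Br)C(C)(C)Cl)[C@H]2CC[C@]1(C)O2 | target

**Step count and risks**

Total step count: 17. Longest linear sequence: 17 steps (from 1; 6 and 9 are purchased).

Steps most likely to fail:

1. Step 12. The carbene may insert into the C5 methylene C–H bonds of the cis side chain, or dimerise, instead of closing onto C10. The fallback closes the same bond by a polar route and sets out from lactone 10. Reduction with i-Bu2AlH (toluene, −78 °C) should give the lactol F1, and PhSO2H with CaCl2 in CH2Cl2 the anomeric phenyl sulfone F2. Swern oxidation of the primary silyl ether should give the aldehyde F3, Wittig reaction with Ph3P=CHOMe the enol ether F4, and mild acid hydrolysis the homologous aldehyde F5. NaBH4 should give the primary alcohol F6 and TsCl in pyridine the tosylate F7. Deprotonation at C10 with LiN(iPr)2 (THF, −78 → 0 °C) and intramolecular 5-exo-tet alkylation should then form the C9–C10 bond in the bridgehead sulfone F8. Reductive desulfonylation with sodium amalgam (Na/Hg, Na2HPO4, MeOH) comes back to the route at compound 20.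

2. Step 5. SN2 attack at the hindered secondary epoxide carbon may be slow, so that base-induced isomerisation of the epoxide to an allylic alcohol or loss of a silyl group competes. The fallback sets out from epoxy alcohol 4. Hydroxyl-directed opening at C6 with Et2AlC≡CH (toluene, 0 °C) should give the alkynyl diol F9, and silylation of the primary hydroxyl (Et3SiCl, imidazole) the silyl ether F10. Palladium-catalysed cyclocarbonylation of the homopropargylic tertiary alcohol (PdCl2, thiourea, CO, acetone, 50 °C) should give the α-methylene lactone F11. Conjugate reduction with LiB(sec-Bu)3H (THF, −78 °C) and alkylation of the resulting enolate with 9 comes back to the route at compound 10.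

3. Step 16. The tertiary chlorosulfite may eliminate toward an isopropenyl group, chloride may enter at C14 of the bromonium ion and scramble the halogens, or HCl may remove the silyl ether. The fallback reverses the order of halogen entry and sets out from epoxide 21. ClTi(OiPr)3 (CH2Cl2, −20 °C) should deliver chloride to the tertiary epoxide carbon with the C14–O bond intact and give the (14R)-chlorohydrin F12. Appel bromination (PPh3, CBr4, CH2Cl2) with inversion at C14 comes back to the route at compound 24.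

Further compounds
F1 | step 12 | lactol from 10 (anomeric mixture) | C=C[C@@](C)(O[Si](CC)(CC)CC)CC[C@H]1[C@](C)(CCC=C(C)C)C(O)O[C@@]1(C)CO[Si](CC)(CC)CC
F2 | step 12 | anomeric phenyl sulfone (anomeric mixture) | C=C[C@@](C)(O[Si](CC)(CC)CC)CC[C@H]1[C@](C)(CCC=C(C)C)C(S(=O)(=O)c2ccccc2)O[C@@]1(C)CO[Si](CC)(CC)CC
F3 | step 12 | sulfonyl oxolane-2-carbaldehyde | C=C[C@@](C)(O[Si](CC)(CC)CC)CC[C@H]1[C@](C)(CCC=C(C)C)C(S(=O)(=O)c2ccccc2)O[C@@]1(C)C=O
F4 | step 12 | methyl enol ether (E/Z mixture) | C=C[C@@](C)(O[Si](CC)(CC)CC)CC[C@H]1[C@](C)(CCC=C(C)C)C(S(=O)(=O)c2ccccc2)O[C@@]1(C)C=COC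
F5 | step 12 | homologous aldehyde (C9 aldehyde) | C=C[C@@](C)(O[Si](CC)(CC)CC)CC[C@H]1[C@](C)(CCC=C(C)C)C(S(=O)(=O)c2ccccc2)O[C@@]1(C)CC=O
F6 | step 12 | primary alcohol at C9 | C=C[C@@](C)(O[Si](CC)(CC)CC)CC[C@H]1[C@](C)(CCC=C(C)C)C(S(=O)(=O)c2ccccc2)O[C@@]1(C)CCO
F7 | step 12 | C9 tosylate | C=C[C@@](C)(O[Si](CC)(CC)CC)CC[C@H]1[C@](C)(CCC=C(C)C)C(S(=O)(=O)c2ccccc2)O[C@@]1(C)CCOS(=O)(=O)c3ccc(C)cc3
F8 | step 12 | bridgehead phenyl sulfone of the 7-oxabicyclo[2.2.1]heptane | C=C[C@@](C)(O[Si](CC)(CC)CC)CC[C@H]1[C@](C)(CCC=C(C)C)[C@@]2(S(=O)(=O)c3ccccc3)CC[C@]1(C)O2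
F9 | step 5 | alkynyl diol from C6 opening of 4 | C=C[C@@](C)(O[Si](CC)(CC)CC)CC[C@@H](C#C)[C@@](C)(O)CO
F10 | step 5 | primary triethylsilyl ether of F9 | C=C[C@@](C)(O[Si](CC)(CC)CC)CC[C@@H](C#C)[C@@](C)(O)CO[Si](CC)(CC)CC
F11 | step 5 | α-methylene γ-lactone | C=C[C@@](C)(O[Si](CC)(CC)CC)CC[C@H]1C(=C)C(=O)O[C@@]1(C)CO[Si](CC)(CC)CC
F12 | step 16 | (14R)-chlorohydrin, tertiary chloride and secondary alcohol | C=C[C@@](C)(O[Si](CC)(CC)CC)CC[C@H]1[C@](C)(CC[C@@H](O)C(C)(C)Cl)[C@H]2CC[C@]1(C)O2
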